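At late times the substrate and intermediate readings of the noon and dusk runs lie within scatter of zero, so what stands then is a split: the substrate gives the intermediate, the second nucleophile captures it as other capture product, and target appears along with the dissolving gas.

| flask | substrate | second nucleophile | gas | temperature | remark | time |
|---|---|---|---|---|---|---|
| noon | 0.50 M | 2 equiv | 160 mM (held) | −2 °C | run made earlier |  |
| winter | 0.50 M | 4.5 equiv | 160 mM (held) | 14 °C | run made earlier |  |
| dusk | 0.25 M | 3 equiv | 160 mM (held) | −2 °C | run made earlier |  |
| Friday's | 0.50 M | 3.00 equiv | 160 mM (held) | 0 °C |  | 2.0 h |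
| Sunday's | 0.50 M | 3.00 equiv | 160 mM (held) | 10 °C |  | 2.0 h |

noon run (percent of the substrate charged)

| time / h | substrate / % | target / % | intermediate / % | other capture product / % |
|---|---|---|---|---|
| 0.333 | 53 | 5 | 17 | 32 |
| 0.667 | 19 | 5 | 12 | 56 |
| 1.00 | 11 | 7 | 6 | 72 |
| 1.33 | 7 | 9 | 4 | 76 |
| 1.50 | 1 | 12 | 2 | 82 |
| 2.00 | 6 | 12 | 0 | 83 |
| 2.50 | 2 | 17 | 0 | 82 |

winter run (percent of the substrate charged)

| time / min | substrate / % | target / % | intermediate / % | other capture product / % |
|---|---|---|---|---|
| 6.00 | 21 | 1 | 5 | 69 |
| 10.0 | 10 | 1 | 2 | 88 |
| 12.0 | 2 | 2 | 4 | 94 |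
| 20.0 | 0 | 0 | 0 | 100 |
| 30.0 | 0 | 2 | 0 | 97 |
| 50.0 | 0 | 0 | 0 | 96 |
| 80.0 | 1 | 0 | 0 | 100 |

dusk run (percent of the substrate charged)

| time / h | substrate / % | target / % | intermediate / % | other capture product / % |
|---|---|---|---|---|
| 0.200 | 66 | 0 | 17 | 12 |
| 0.667 | 21 | 10 | 11 | 51 |
| 1.00 | 7 | 14 | 3 | 69 |
| 1.50 | 5 | 16 | 0 | 74 |
| 2.50 | 0 | 18 | 0 | 81 |

(readings scatter by 2 percentage points)

- at the start none of the gas is in solution

1. which of these there is most of at the end, counted by the substrate in it, Friday's (target / other capture product / intermediate / substrate)
2. which of these there is most of at the end, counted by the substrate in it, Sunday's (target / other capture product / intermediate / substrate)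
3. final amount of the leader among these, as a percentage of the substrate charged, in Friday's
4. final amount of the leader among these, as a percentage of the substrate charged, in Sunday's

We reckon in a chain. The noon substrate readings give a half-life of 16.7 min, shorter than the 2.0 h of Friday's, so we count both new flasks as finished. The substrate is the limiting reagent, and [second nucleophile] falls as it is consumed, so freezing it at its mean is a rough approximation. That mean is 0.795 M in the noon run and 0.649 M in the dusk run.

Target over other capture product at the last reading, times that mean, gives 0.165 M for noon and 0.144 M for dusk. Their mean is the capture ratio, an apparent selectivity factor, of 0.154 M at −2 °C. With a frozen mean of 1.25 M, Friday's would hold 89.0% other capture product.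

The weak link is temperature. The winter substrate half-life reads 2.66 min, shorter than the noon one, and the gas starts undissolved. From 12.0 min on, winter target averages 0.800% and other capture product 97.4%, with a scatter of 2 percentage points on each reading. So the winter ratio, 0.0165 M, is rough.

Friday's, at 0 °C, stands close to the cold runs, so we commit to the 89.0% above. Sunday's 10 °C stands nearer winter's 14 °C than noon's −2 °C, so if the logarithm of the ratio falls steadily with temperature, Sunday's ratio lies between the geometric mean of the cold and winter ratios, 0.0505 M, and the winter ratio itself. With the frozen mean these give 96.1% and 98.7% other capture product, and for Sunday's we commit to their mean, 97.4%.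

The forecast names other capture product for Friday's at 89% (84% to 93%) and other capture product for Sunday's at 96% (92% to 99%). Its Friday's figure matches ours, and its Sunday's figure stands below ours. For Sunday's it expects the capture to finish “mostly before the gas arrives”.

The flasks give other capture product at 90.9% on Friday's and other capture product at 96.9% on Sunday's, with target at 8.59% and 3.10%.

    substrate → intermediate (k = 7.70 × 10⁻⁴ s⁻¹, Ea = 78.0 kJ mol⁻¹)
    first nucleophile + intermediate → target (k = 0.00960 M⁻¹ s⁻¹, Ea = 59.0 kJ mol⁻¹)
    second nucleophile + intermediate → other capture product (k = 0.00270 M⁻¹ s⁻¹, Ea = 68.0 kJ mol⁻¹)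
    gas ⇌ first nucleophile, rate k4*(csat - [first nucleophile]) (kL = 2.30 × 10⁻⁴ s⁻¹)
    (constants at 0 °C)

In Sunday's flask at 0.0744 h, the intermediate has a half-life of 1.1 min by the second nucleophile path and 1.0 h by the first nucleophile path. The second nucleophile path therefore uses it 55 times as fast, and by 0.400 h has 97% of its turnover behind it. Against the cold 0.154 M, the results give a capture ratio of 0.120 M for Friday's and 0.0403 M for Sunday's . Carried to the neighbour flask with 1.20 equiv of second nucleophile, Sunday's ratio gives 90.3% other capture product, and that flask holds 89.5%.

The runs come from a simulation with constants of no real substance; scatter was added.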